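The data are simulated with constants of no real substance, and the scatter is random.

Count J, the product you want, against its rival Z.

| flask | E | D | L | G | X | temperature | remark | time |
|---|---|---|---|---|---|---|---|---|
| Saturday's | 0.50 M | 0.50 M | 2.2 M | 1 mM | 0.50 mM | 55 °C | run made earlier |  |
| Tuesday's | 0.50 M | 0.50 M | 2.2 M | 1 mM | 0.50 mM | 90 °C | run made earlier |  |
| delta | 1.0 M | 1.0 M | 2.20 M | 1.0 mM | 0.50 mM | 90 °C |  | 12 d |
| eta | 1.0 M | 1.0 M | 2.20 M | 1.0 mM | 0.50 mM |  | at 60 °C until 4.0 d, from then on at 120 °C | 12 d |
| epsilon | 1.0 M | 1.0 M | 2.20 M | 1.0 mM | 0.50 mM | 120 °C |  | 12 d |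
| beta | 1.0 M | 1.0 M | 2.20 M | 1.0 mM | 0.50 mM | 60 °C |  | 12 d |

- Saturday's (time / d: J / %, Z / %): 4.00: 48.1, 21.7; 10.0: 62.4, 28.9; 15.0: 66.0, 30.9; 30.0: 66.0, 32.4; 50.0: 66.6, 32.7; 60.0: 66.9, 34.0
- Tuesday's (time / d: J / %, Z / %): 0.625: 55.2, 24.2; 1.67: 60.5, 34.6; 3.00: 59.9, 38.5; 5.00: 61.0, 39.7; 8.00: 60.8, 40.0; 10.0: 61.2, 40.1; 12.0: 60.8, 39.1

(scatter of a reading: 0.5 percentage points)

1. the best flask by excess of J over Z; "all alike" if 1.5 percentage points covers them all (delta / eta / epsilon / beta / all alike)
2. excess of J over Z at the end, delta
3. excess of J over Z at the end, eta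
4. excess of J over Z at the end, epsilon
5. excess of J over Z at the end, beta

- G is single-handed; E and D are mirror images of each other, charged as a racemate, each of them at the stated concentration
- the numbers in the tables scatter by 0.5 percentage points (one standard deviation)
- an excess is the difference of the two amounts in percent of their sum
- an excess is below zero if the other one leads

Read the end of Saturday's run first: J reaches 66.9%, more than the half of the charge that was E. So E gives J, D gives Z, and something turns D into E; take that to be X, which makes this a dynamic kinetic resolution. Now read Tuesday's run after 0.625 d: J gains 5.6 percentage points and Z gains 15 points, more to Z than to J, although J led early. Read that as the interconversion having ended while substrate remained. That end is the crossing: from then on each E left becomes J and each D left becomes Z.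

So define the lead Λ, J − Z + E − D in percent of the E and D charged. Once interconversion ends it holds still, and at full conversion it equals the excess. Saturday's reading at 4.00 d, with E and D taken about equal, gives 26 points. That is my figure for eta, taken from a run at 55 °C for a first stage at 60 °C, and assuming that interconversion is over during its hot stage after 4.0 d.

At the ends of the runs, with E − D taken as nil, Λ reads 33 points on Saturday and 22 points on Tuesday. I keep Tuesday's figure for delta, which runs at the same temperature; its L at 2.20 M stands above the 2.00 M of E and D. Extending the straight line through those two readings to 120 °C gives my estimate for epsilon, about 12 points. Saturday's run is unfinished at 10.0 d, with J and Z adding to 91.3%, so I expect beta to be unfinished at 12 d and take my estimate from that run's excess there, 36.7%, which stands higher than that run's final lead.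

The forecast names beta and gives 35% for delta, 31% for eta, 27% for epsilon and 36.5% for beta. Its ground is that, if acylation is first order in L, “late L starvation favours racemisation and raises the excess”. We part on delta and epsilon, where my figures stand lower.

The flasks give beta at 37.6%, ahead of eta at 26.8%, delta at 20.4% and epsilon at 7.04%.

    L + G + E → G + J (k = 0.240 L² mol⁻² min⁻¹, Ea = 69.0 kJ mol⁻¹)
    X → Q (k = 4.70 × 10⁻⁴ min⁻¹, Ea = 100 kJ mol⁻¹)
    E + X ⇌ D + X, rate k3*[X]*[E] forward; the back reaction follows from the equilibrium constant (k = 14.0 L mol⁻¹ min⁻¹, Ea = 50.0 kJ mol⁻¹)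
    L + G + D → G + Z (k = 0.100 L² mol⁻² min⁻¹, Ea = 60.0 kJ mol⁻¹)
    (constants at 60 °C)

In eta at the change, X stood at 6.67% of its charge, and Λ there was 27 points, beside the 26 points read from Saturday's run. Beta at 12.0 d shows 37.6% but holds Λ of 30 points, and at 120 d its excess reads 30.4%.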